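**Retrosynthetic overview**
1. Target 17 ⇐ Ru-catalysed Alder-ene coupling of allyl acid 10 with alkynyl acyl-pyranone 16; this makes the skipped-diene C–C bond and moves the alkene next to C2.
2. 16 ⇐ C-acylation of (R)-dihydropyranone 13 with pent-4-ynoic acid 14; 13 ⇐ organocatalytic asymmetric transfer hydrogenation of achiral triacetic acid lactone 11 (new reaction, sets C6).
3. 10 ⇐ Fráter–Seebach allylation and in-flask saponification of β-hydroxy ester 5 (sets C2); 5 ⇐ hydroxyl-directed hydrogenation of allylic alcohol 4 (sets C4).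
4. 4 ⇐ Lewis-base-catalysed, metal-free enantioselective acetate aldol of tiglic aldehyde 1 with silyl ketene acetal 2 (sets C3, the first stereocentre of this branch).
5. Rings: the only ring (the pyranone) is bought as 11 and only reduced; no ring is formed.

Assumption: the target is made as the enol tautomer drawn in the SMILES, and the catalyst enantiomer named in step 1 is the one expected to give the stated facial sense (the mirror-image catalyst is used if the sense proves opposite).

**Step 1**
Reactants: 1 (E)-2-methylbut-2-enal (tiglic aldehyde); 2 tert-butyl[(1-methoxyethenyl)oxy]dimethylsilane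
Product: 4 methyl (3S,4E)-3-hydroxy-4-methylhex-4-enoate, via trichlorosilyl aldolate 3 (not isolated)
Conditions: SiCl4 (1.2 equiv), (S,S)-bisphosphoramide (binaphthyl-2,2′-diamine-derived, (CH2)5-linked; 2 mol %), CH2Cl2, −78 °C; sat. aq NaHCO3
Reagents that add atoms: silicon tetrachloride, Cl[Si](Cl)(Cl)Cl (the SiCl3 group of 3 only; nothing of it stays in 4)
Why: Lewis-base-catalysed Mukaiyama-type acetate aldol addition (chiral phosphoramide-bound SiCl3+ as the Lewis acid), which works best with conjugated non-enolisable aldehydes such as α-methyl enals; the chiral silicon cation binds 1 and exposes its Si face to 2, setting C3 as S, and aqueous work-up cleaves the O–SiCl3 bond of 3.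

**Step 2**
Reactants: 4 methyl (3S,4E)-3-hydroxy-4-methylhex-4-enoate
Product: 5 methyl (3S,4S)-3-hydroxy-4-methylhexanoate
Conditions: [Rh(nbd)(dppb)]BF4 (5 mol %), H2 (45 bar), CH2Cl2, rt
Reagents that add atoms: none
Why: Hydroxyl-directed homogeneous hydrogenation (cationic Rh): the C3–OH and the alkene chelate Rh, A(1,2) strain with the vinylic methyl fixes the rotamer in which C3–H lies next to that methyl, and H2 is delivered to the alkene face on the side of the oxygen, making C4 S (OH/CH3 syn) while the ester is untouched.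

**Step 3**
Reactants: 5 methyl (3S,4S)-3-hydroxy-4-methylhexanoate; 6 allyl bromide
Product: 10 (2R,3R,4S)-3-hydroxy-4-methyl-2-(prop-2-en-1-yl)hexanoic acid, via dilithio dianion 7 (not isolated), via methyl ester 8 (not isolated), via lithium carboxylate 9 (not isolated)
Conditions: LDA (2.2 equiv), THF, −78 → −20 °C; 6 (1.5 equiv), DMPU, −78 → 0 °C; then LiOH·H2O (6 equiv), MeOH/H2O, rt → 40 °C; 1 M HCl to pH 2
Reagents that add atoms: lithium diisopropylamide, [Li+].CC(C)[N-]C(C)C (the lithium of 7 only); lithium hydroxide, [Li+].[OH-] (the carboxyl OH oxygen of 10 and the lithium of 9)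
Why: Fráter–Seebach alkylation followed by saponification in the same flask: the chelated alkoxide-enolate 7 is allylated on the face away from the C3 sec-butyl group to give the 2,3-anti (2R) ester 8, and hydroxide then cleaves the methyl ester (and any allyl ester formed from excess 6) without touching the stereocentres.

**Step 4**
Reactants: 11 4-hydroxy-6-methyl-2H-pyran-2-one (triacetic acid lactone)
Product: 13 (6R)-4-hydroxy-6-methyl-5,6-dihydro-2H-pyran-2-one, via pyran dienol 12 (not isolated)
Conditions: Hantzsch ester (diethyl 2,6-dimethyl-1,4-dihydropyridine-3,5-dicarboxylate, 1.3 equiv), 3,3′-bis(2,4,6-triisopropylphenyl)-H8-BINOL N-triflylphosphoramide (5 mol %; the enantiomer that gives the drawn 6R configuration), 4 Å MS, CHCl3, 45 °C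
Reagents that add atoms: none
Why: Proposed new method: Brønsted-acid-catalysed asymmetric transfer hydrogenation of a 2-pyranone, in which the strong chiral acid protonates 11 (through its 2-hydroxy-4-pyranone tautomer) to a 2,4-dihydroxy-6-methylpyrylium held as a contact ion pair with the chiral phosphoramidate, the Hantzsch ester (hydrogen-bonded to P=O) transfers hydride to the Si face of C6, the only electrophilic ring carbon without a hydroxyl donor, setting 6R, and dienol 12 tautomerises to the non-aromatic β-keto lactone 13, which cannot form a pyrylium and is not reduced further; the closest known reaction types are chiral phosphoric acid/Hantzsch ester transfer hydrogenation of quinolines, pyridines and benzopyrylium ions and the metal-catalysed asymmetric hydrogenation of the C5=C6 bond of this same pyranone.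

**Step 5**
Reactants: 13 (6R)-4-hydroxy-6-methyl-5,6-dihydro-2H-pyran-2-one; 14 pent-4-ynoic acid
Product: 16 (6R)-4-hydroxy-6-methyl-3-(pent-4-ynoyl)-5,6-dihydro-2H-pyran-2-one, via enol ester 15 (not isolated)
Conditions: 14 (1.1 equiv), DCC (1.2 equiv), DMAP (0.3 equiv), CH2Cl2, 0 °C → rt, then 40 °C
Reagents that add atoms: none
Why: Steglich-type O-acylation of the enol followed by DMAP-mediated O→C acyl migration (Fries-type 1,3-shift) to the hydrogen-bonded 3-acyl tricarbonyl, the thermodynamic product; C6 and the alkyne are not involved.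

**Step 6**
Reactants: 10 (2R,3R,4S)-3-hydroxy-4-methyl-2-(prop-2-en-1-yl)hexanoic acid; 16 (6R)-4-hydroxy-6-methyl-3-(pent-4-ynoyl)-5,6-dihydro-2H-pyran-2-one
Product: 17 (2R,3E)-2-[(1R,2S)-1-hydroxy-2-methylbutyl]-9-[(6R)-4-hydroxy-6-methyl-2-oxo-5,6-dihydro-2H-pyran-3-yl]-6-methylidene-9-oxonon-3-enoic acid (target)
Conditions: [CpRu(MeCN)3]PF6 (10 mol %), acetone, rt
Reagents that add atoms: none
Why: Ruthenium-catalysed alkene–alkyne coupling (Trost Alder-ene reaction): oxidative cyclisation to a ruthenacyclopentene, β-hydride elimination from the allylic CH2 and reductive elimination give the branched 1,4-diene with an E-disubstituted alkene, a coupling I recall being used on unprotected partners in the closely related alternaric acid series, and C2 keeps its hydrogen so no stereocentre is touched.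

**Compound list**
1 | (E)-2-methylbut-2-enal (tiglic aldehyde) | C/C=C(\C)C=O | starting material
2 | tert-butyl[(1-methoxyethenyl)oxy]dimethylsilane | C=C(OC)O[Si](C)(C)C(C)(C)C | starting material
3 | methyl (3S,4E)-4-methyl-3-[(trichlorosilyl)oxy]hex-4-enoate | COC(=O)C[C@H](O[Si](Cl)(Cl)Cl)/C(C)=C/C | intermediate
4 | methyl (3S,4E)-3-hydroxy-4-methylhex-4-enoate | COC(=O)C[C@H](O)/C(C)=C/C | intermediate
5 | methyl (3S,4S)-3-hydroxy-4-methylhexanoate | COC(=O)C[C@H](O)[C@@H](C)CC | intermediate
6 | allyl bromide (3-bromoprop-1-ene) | C=CCBr | starting material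
7 | dilithium (1E,3R,4S)-1-methoxy-4-methylhex-1-ene-1,3-bis(olate) | CO/C([O-])=C/[C@H]([O-])[C@@H](C)CC.[Li+].[Li+] | intermediate
8 | methyl (2R,3R,4S)-3-hydroxy-4-methyl-2-(prop-2-en-1-yl)hexanoate | C=CC[C@@H](C(=O)OC)[C@H](O)[C@@H](C)CC | intermediate
9 | lithium (2R,3R,4S)-3-hydroxy-4-methyl-2-(prop-2-en-1-yl)hexanoate | C=CC[C@@H](C(=O)[O-])[C@H](O)[C@@H](C)CC.[Li+] | intermediate
10 | (2R,3R,4S)-3-hydroxy-4-methyl-2-(prop-2-en-1-yl)hexanoic acid | C=CC[C@@H](C(=O)O)[C@H](O)[C@@H](C)CC | intermediate
11 | 4-hydroxy-6-methyl-2H-pyran-2-one | CC1=CC(O)=CC(=O)O1 | starting material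
12 | (6R)-6-methyl-6H-pyran-2,4-diol | OC1=CC(O)=C[C@@H](C)O1 | intermediate
13 | (6R)-4-hydroxy-6-methyl-5,6-dihydro-2H-pyran-2-one | O=C1C=C(O)C[C@@H](C)O1 | intermediate
14 | pent-4-ynoic acid | C#CCCC(=O)O | starting material
15 | (6R)-6-methyl-2-oxo-5,6-dihydro-2H-pyran-4-yl pent-4-ynoate | O=C1C=C(OC(=O)CCC#C)C[C@@H](C)O1 | intermediate
16 | (6R)-4-hydroxy-6-methyl-3-(pent-4-ynoyl)-5,6-dihydro-2H-pyran-2-one | C#CCCC(=O)C1=C(O)C[C@@H](C)OC1=O | intermediate
17 | (2R,3E)-2-[(1R,2S)-1-hydroxy-2-methylbutyl]-9-[(6R)-4-hydroxy-6-methyl-2-oxo-5,6-dihydro-2H-pyran-3-yl]-6-methylidene-9-oxonon-3-enoic acid | C=C(C/C=C/[C@@H](C(=O)O)[C@H](O)[C@@H](C)CC)CCC(=O)C1=C(O)C[C@@H](C)OC1=O | target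

**Step count and risks**
Total steps: 6. Longest linear sequence: 4 (steps 1, 2, 3, 6).

Most likely to fail:

1. Step 4 (the proposed new transfer hydrogenation). The pyranone may not be basic enough to be activated, hydride may add at C4 (leading to 6-methyl-2-pyranone after loss of water), or the ee may be low. The fallback sets out from 11 and comes back at 13. It replaces ion-pair hydride transfer by inner-sphere metal catalysis: asymmetric hydrogenation with H2 (50–60 bar) and a cationic Ru(II) catalyst carrying an atropisomeric diphosphine (MeO-BIPHEP or BINAP type) in i-PrOH/CH2Cl2 at 50–60 °C. To my knowledge this is a reported reaction of this very pyranone and saturates only C5=C6. It makes no new compound (F0).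

2. Step 6 (Alder-ene coupling). The chelating acyl-pyranone and the free acid may inhibit the cationic Ru catalyst, or the branched/linear ratio may be poor. The fallback sets out from 8 and 14 and comes back at 17; it joins the pyranone after the diene is made instead of before. Step 3 is stopped with aq NH4Cl before hydroxide is added and 8 is isolated. Ester 8 and acid 14, both non-chelating, are coupled with [CpRu(MeCN)3]PF6 in acetone to give (6E,8R,9R,10S)-9-hydroxy-8-(methoxycarbonyl)-10-methyl-4-methylidenedodec-6-enoic acid F3. F3 is then condensed with 13 (DCC, DMAP, CH2Cl2) through the enol ester (6R)-6-methyl-2-oxo-5,6-dihydro-2H-pyran-4-yl (6E,8R,9R,10S)-9-hydroxy-8-(methoxycarbonyl)-10-methyl-4-methylidenedodec-6-enoate F4, which rearranges to methyl (2R,3E)-2-[(1R,2S)-1-hydroxy-2-methylbutyl]-9-[(6R)-4-hydroxy-6-methyl-2-oxo-5,6-dihydro-2H-pyran-3-yl]-6-methylidene-9-oxonon-3-enoate F5. The methyl ester is finally cleaved with Me3SnOH (1,2-dichloroethane, 70 °C), giving 17.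

3. Step 2 (directed hydrogenation). The diastereoselectivity rests on A(1,2) strain against a methyl group only and may be modest; alkene isomerisation is also possible. The fallback sets out from 4 and comes back at 5; it replaces substrate direction by catalyst control. Alcohol 4 is silylated (TBSCl, imidazole, DMF) to methyl (3S,4E)-3-[(tert-butyldimethylsilyl)oxy]-4-methylhex-4-enoate F1. The now non-coordinating trisubstituted alkene is hydrogenated with a chiral Ir–phosphine-oxazoline (P,N) catalyst (BArF salt, H2 50 bar, CH2Cl2; ligand enantiomer chosen for 4S) to methyl (3S,4S)-3-[(tert-butyldimethylsilyl)oxy]-4-methylhexanoate F2. Desilylation with HF·pyridine in THF gives 5.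

**Further compounds**
F0 | step 4 | none | none
F1 | step 2 | methyl (3S,4E)-3-[(tert-butyldimethylsilyl)oxy]-4-methylhex-4-enoate | COC(=O)C[C@H](O[Si](C)(C)C(C)(C)C)/C(C)=C/C
F2 | step 2 | methyl (3S,4S)-3-[(tert-butyldimethylsilyl)oxy]-4-methylhexanoate | COC(=O)C[C@H](O[Si](C)(C)C(C)(C)C)[C@@H](C)CC
F3 | step 6 | (6E,8R,9R,10S)-9-hydroxy-8-(methoxycarbonyl)-10-methyl-4-methylidenedodec-6-enoic acid | C=C(C/C=C/[C@@H](C(=O)OC)[C@H](O)[C@@H](C)CC)CCC(=O)O
F4 | step 6 | (6R)-6-methyl-2-oxo-5,6-dihydro-2H-pyran-4-yl (6E,8R,9R,10S)-9-hydroxy-8-(methoxycarbonyl)-10-methyl-4-methylidenedodec-6-enoate | C=C(C/C=C/[C@@H](C(=O)OC)[C@H](O)[C@@H](C)CC)CCC(=O)OC1=CC(=O)O[C@H](C)C1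
F5 | step 6 | methyl (2R,3E)-2-[(1R,2S)-1-hydroxy-2-methylbutyl]-9-[(6R)-4-hydroxy-6-methyl-2-oxo-5,6-dihydro-2H-pyran-3-yl]-6-methylidene-9-oxonon-3-enoate | C=C(C/C=C/[C@@H](C(=O)OC)[C@H](O)[C@@H](C)CC)CCC(=O)C1=C(O)C[C@@H](C)OC1=O
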